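**Strategy.** The α‑methylene‑γ‑butyrolactone (O–C12–C11(=C13)–C7–C6, germacrane numbering) is cut off in one piece as 2‑bromoacrylic acid. C11–C7 and O–C6 are traced back to the C6=C7 end of a C4=C5–C6=C7 diene in a ten‑membered (1(10)E,4Z,6E)‑triene. The key step is a palladium‑catalysed Larock‑type heteroannulation: syn‑carbopalladation attaches C11 to C7, and the carboxylate oxygen then closes the lactone on C6 of the C4–C5–C6 π‑allyl. This sets C6 and C7 (trans‑fused) and keeps the 4Z olefin, which is allylic to C6. The triene comes from (S)‑carvone by anionic oxy‑Cope ring expansion, which fixes C8 and all ring‑olefin geometries.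

Key step: step 9

Remark: germacrane numbering is used from compound 11 on (ring C1–C10, C14 and C15 the methyls on C10 and C4, C11–C13 the lactone carbons); compounds 1, 5, 15 and 18 are assumed to be bought.

Step 1
Reactants: 1 (S)-(+)-carvone
Product: 2 (1S,5S)-cis-carveol
Conditions: NaBH4, CeCl3·7H2O, MeOH, −78 °C
Reagents that add atoms: none
Why: Luche 1,2‑reduction, in which axial hydride delivery to the half‑chair with equatorial isopropenyl should give the carbinol cis to the isopropenyl group (1S).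

Step 2
Reactants: 2 (1S,5S)-cis-carveol
Product: 3 (1S,5S)-cis-carveol tert-butyldimethylsilyl ether
Conditions: TBSCl, imidazole, DMF, 23 °C
Reagents that add atoms: tert-butyldimethylsilyl chloride, CC(C)(C)[Si](C)(C)Cl
Why: standard silylation of a secondary allylic alcohol, which touches no stereocenter.

Step 3
Reactants: 3 (1S,5S)-cis-carveol tert-butyldimethylsilyl ether
Product: 4 (4S,6S)-4-(tert-butyldimethylsilyloxy)-3-methyl-6-(prop-1-en-2-yl)cyclohex-2-en-1-one
Conditions: CrO3, 3,5-dimethylpyrazole, CH2Cl2, −20 °C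
Reagents that add atoms: chromium trioxide, O=[Cr](=O)=O
Why: allylic C–H oxidation (Salmond conditions) at the only ring methylene allylic to the trisubstituted olefin should give the transposed enone, and the non‑basic medium should leave the isopropenyl‑bearing α‑stereocenter and the exocyclic olefin in place.

Step 4
Reactants: 5 4-methoxybenzyl alcohol
Product: 6 4-methoxybenzyl vinyl ether
Conditions: vinyl acetate, [Ir(cod)Cl]2 (1 mol %), Na2CO3, toluene, 100 °C
Reagents that add atoms: vinyl acetate, CC(=O)OC=C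
Why: iridium‑catalysed transvinylation of an alcohol with vinyl acetate (Ishii vinyl ether synthesis).

Step 5
Reactants: 6 4-methoxybenzyl vinyl ether
Product: 8 (Z)-1-bromo-2-(4-methoxybenzyloxy)ethene, via dibromo ether 7 (not isolated)
Conditions: Br2, CH2Cl2, −78 °C; then i-Pr2NEt, 0 → 40 °C
Reagents that add atoms: bromine, BrBr
Why: bromination of the enol ether and dehydrobromination of the α‑bromo ether is the classical route to 2‑alkoxyvinyl bromides; the Z isomer should predominate (cis effect) and is purified by chromatography, and residual E isomer is destroyed at the lithiation stage.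

Step 6
Reactants: 8 (Z)-1-bromo-2-(4-methoxybenzyloxy)ethene, 4 (4S,6S)-4-(tert-butyldimethylsilyloxy)-3-methyl-6-(prop-1-en-2-yl)cyclohex-2-en-1-one
Product: 10 (1S,4S,6S)-4-(tert-butyldimethylsilyloxy)-1-[(Z)-2-(4-methoxybenzyloxy)ethenyl]-3-methyl-6-(prop-1-en-2-yl)cyclohex-2-en-1-ol, via vinyllithium 9 (not isolated)
Conditions: 8, t-BuLi (2 equiv), Et2O, −78 °C; then 4, THF, −78 °C; aq. NH4Cl
Reagents that add atoms: none
Why: bromine–lithium exchange with retention gives the O‑chelated, configurationally stable (Z)-2-alkoxyvinyllithium, which should add 1,2 to the enone from the face opposite to the cis‑disposed isopropenyl and silyloxy groups, so that the new alkenyl group is trans to isopropenyl.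

Step 7
Reactants: 10 (1S,4S,6S)-4-(tert-butyldimethylsilyloxy)-1-[(Z)-2-(4-methoxybenzyloxy)ethenyl]-3-methyl-6-(prop-1-en-2-yl)cyclohex-2-en-1-ol
Product: 13 (3S,8R)-3-(tert-butyldimethylsilyloxy)-8-(4-methoxybenzyloxy)-4,10-dimethylcyclodeca-1(10)E,4Z,6-trien-6-yl trifluoromethanesulfonate (C5 and C8 trans across C6=C7), via potassium alkoxide 11 (not isolated), via potassium dienolate 12 (not isolated)
Conditions: KN(SiMe3)2, 18-crown-6, THF, −78 → 0 °C; then PhNTf2, −78 °C
Reagents that add atoms: N-phenylbis(trifluoromethanesulfonimide), O=S(=O)(N(c1ccccc1)S(=O)(=O)C(F)(F)F)C(F)(F)F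
Why: anionic oxy‑Cope rearrangement through a chair transition state with both ring bonds equatorial, in which the Z enol ether places the ether oxygen axial and creates C8 as 8R, the equatorial ring bonds give the 1(10)E olefin and the ring‑trans C6=C7 enolate, O‑sulfonylation keeps that geometry, and the C8–O bond lies in the nodal plane of the enolate as formed, which should slow β‑elimination at low temperature.

Step 8
Reactants: 13 (3S,8R)-3-(tert-butyldimethylsilyloxy)-8-(4-methoxybenzyloxy)-4,10-dimethylcyclodeca-1(10)E,4Z,6-trien-6-yl trifluoromethanesulfonate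
Product: 14 (3S,8R)-3-(tert-butyldimethylsilyloxy)-8-(4-methoxybenzyloxy)-4,10-dimethylcyclodeca-1(10)E,4Z,6E-triene
Conditions: Pd(OAc)2 (5 mol %), PPh3, HCO2H, n-Bu3N, DMF, 40 °C; product used at once
Reagents that add atoms: none
Why: palladium‑catalysed formate reduction of an alkenyl triflate replaces OTf by H with retention and should give the 6E olefin of the 4Z,6E‑diene.

Step 9
Reactants: 14 (3S,8R)-3-(tert-butyldimethylsilyloxy)-8-(4-methoxybenzyloxy)-4,10-dimethylcyclodeca-1(10)E,4Z,6E-triene, 15 2-bromoacrylic acid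
Product: 16 (3S,6R,7R,8R)-3-(tert-butyldimethylsilyloxy)-8-(4-methoxybenzyloxy)germacra-1(10)E,4Z,11(13)-trien-12,6-olide
Conditions: 15 (2 equiv), Pd(OAc)2 (10 mol %), P(2-furyl)3 (20 mol %), Ag2CO3, MeCN, 35 °C
Reagents that add atoms: none
Why: Zerovalent palladium inserts into the C–Br bond of 15, the alkenylpalladium carboxylate adds syn across C6=C7 with carbon going to the less substituted diene terminus C7, and the resulting C4–C5–C6 π‑allyl complex is captured at C6 by the palladium‑bound carboxylate oxygen, which closes the lactone and returns zerovalent palladium. The closest known reaction is the Larock heteroannulation of 1,3‑dienes by aryl and vinylic halides that carry a hydroxyl, amino or carboxyl group. The five‑membered lactone closes in a 5‑exo sense on the allyl terminus C6 (bond O–C6), in preference to a seven‑membered ring at the fully substituted C4. C7 is set by the face of carbopalladation: the ring spans one face of the trans C6=C7 bond, and attack on the open face, anti to the C8–C9 bond with the C8 ether oxygen in the inside position, should give 7R; C6 is set by delivery of oxygen from the palladium face (cis addition to a trans olefin), which should give the 6R, trans‑fused lactone. The step needs regioselectivity for C7 over C4, chemoselectivity for the conjugated diene over the isolated C1=C10 olefin, and retention of the 4Z geometry; these rest on the substitution pattern of the diene, on the faster insertion of conjugated dienes, and on the trisubstituted C4 terminus, which resists π–σ–π exchange. The low temperature is chosen to keep the (E,E)-1,5‑diene of 14 from Cope ring contraction.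

Step 10
Reactants: 16 (3S,6R,7R,8R)-3-(tert-butyldimethylsilyloxy)-8-(4-methoxybenzyloxy)germacra-1(10)E,4Z,11(13)-trien-12,6-olide
Product: 17 (3S,6R,7R,8R)-3-(tert-butyldimethylsilyloxy)-8-hydroxygermacra-1(10)E,4Z,11(13)-trien-12,6-olide
Conditions: DDQ, CH2Cl2/pH 7 phosphate buffer, 0 °C
Reagents that add atoms: none
Why: oxidative cleavage of the 4‑methoxybenzyl ether (hydride abstraction, hydrolysis), to which the silyl ether, the lactone and the olefins should be inert.

Step 11
Reactants: 18 methyl angelate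
Product: 19 (Z)-2-methylbut-2-en-1-ol
Conditions: i-Bu2AlH, CH2Cl2, −78 °C; Rochelle salt
Reagents that add atoms: none
Why: 1,2‑reduction of the enoate to the allylic alcohol at low temperature with retention of the Z geometry.

Step 12
Reactants: 19 (Z)-2-methylbut-2-en-1-ol
Product: 20 [(2R,3S)-2,3-dimethyloxiran-2-yl]methanol
Conditions: Ti(Oi-Pr)4 (10 mol %), D-(−)-diethyl tartrate (12 mol %), t-BuOOH, 4 Å molecular sieves, CH2Cl2, −20 °C
Reagents that add atoms: tert-butyl hydroperoxide, CC(C)(C)OO
Why: Sharpless asymmetric epoxidation, in which D-(−)-tartrate directs oxygen to the olefin face that gives the 2R,3S epoxy alcohol and the Z geometry becomes the cis relationship of CH2OH and the C3 methyl.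

Step 13
Reactants: 20 [(2R,3S)-2,3-dimethyloxiran-2-yl]methanol
Product: 22 (2S,3S)-2,3-dimethyloxirane-2-carboxylic acid, via epoxy aldehyde 21 (not isolated)
Conditions: TEMPO (10 mol %), PhI(OAc)2 (2.2 equiv), MeCN/H2O, 0 → 23 °C
Reagents that add atoms: water, O
Why: TEMPO/PhI(OAc)2 oxidation of the primary alcohol through the aldehyde hydrate to the acid (Epp–Widlanski conditions), which leaves the epoxide and both stereocenters untouched.

Step 14
Reactants: 17 (3S,6R,7R,8R)-3-(tert-butyldimethylsilyloxy)-8-hydroxygermacra-1(10)E,4Z,11(13)-trien-12,6-olide, 22 (2S,3S)-2,3-dimethyloxirane-2-carboxylic acid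
Product: 24 (3S,6R,7R,8R)-3-(tert-butyldimethylsilyloxy)-8-[(2S,3S)-2,3-epoxy-2-methylbutanoyloxy]germacra-1(10)E,4Z,11(13)-trien-12,6-olide, via mixed anhydride 23 (not isolated)
Conditions: 22, 2,4,6-Cl3C6H2COCl, Et3N, THF, 23 °C; then 17, DMAP, toluene, 23 °C
Reagents that add atoms: none
Why: Yamaguchi esterification of the hindered C8 alcohol through the DMAP‑activated acyl group of the mixed anhydride, with retention at C8 and under non‑nucleophilic conditions that should spare the glycidic epoxide and the methylene lactone.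

Step 15
Reactants: 24 (3S,6R,7R,8R)-3-(tert-butyldimethylsilyloxy)-8-[(2S,3S)-2,3-epoxy-2-methylbutanoyloxy]germacra-1(10)E,4Z,11(13)-trien-12,6-olide
Product: 25 (3S,6R,7R,8R)-8-[(2S,3S)-2,3-epoxy-2-methylbutanoyloxy]-3-hydroxygermacra-1(10)E,4Z,11(13)-trien-12,6-olide
Conditions: HF·pyridine, pyridine, THF, 0 → 23 °C
Reagents that add atoms: none
Why: fluoride cleavage of the silyl ether under buffered conditions that should spare the lactone, the ester and the glycidic epoxide.

Step 16
Reactants: 25 (3S,6R,7R,8R)-8-[(2S,3S)-2,3-epoxy-2-methylbutanoyloxy]-3-hydroxygermacra-1(10)E,4Z,11(13)-trien-12,6-olide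
Product: 26 (3S,6R,7R,8R)-8-[(2S,3S)-2,3-epoxy-2-methylbutanoyloxy]-3-(3-methylbutanoyloxy)germacra-1(10)E,4Z,11(13)-trien-12,6-olide
Conditions: isovaleric anhydride, DMAP, Et3N, CH2Cl2, 0 °C
Reagents that add atoms: isovaleric anhydride, CC(C)CC(=O)OC(=O)CC(C)C
Why: DMAP‑catalysed acylation of the C3 allylic alcohol with retention.

Step 17
Reactants: 26 (3S,6R,7R,8R)-8-[(2S,3S)-2,3-epoxy-2-methylbutanoyloxy]-3-(3-methylbutanoyloxy)germacra-1(10)E,4Z,11(13)-trien-12,6-olide
Product: 27 (1R,3S,6R,7R,8R,10R)-1,10-epoxy-8-[(2S,3S)-2,3-epoxy-2-methylbutanoyloxy]-3-(3-methylbutanoyloxy)germacra-4Z,11(13)-dien-12,6-olide (CNP0167461.1)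
Conditions: mCPBA, NaHCO3, CH2Cl2, 0 °C
Reagents that add atoms: 3-chloroperoxybenzoic acid, OOC(=O)c1cccc(Cl)c1
Why: Prilezhaev epoxidation, in which C1=C10 is the only electron‑rich olefin (C4=C5 carries two allylic acyloxy groups, C11=C13 is conjugated) and peracid attack on its outer face in the conformer with C14 on the β face, as in 6,12‑trans‑germacranolides, should give the trans 1R,10R epoxide stereospecifically.

**Compound list**

1 | (S)-(+)-carvone | O=C1C[C@@H](C(C)=C)CC=C1C | starting material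
2 | (1S,5S)-cis-carveol | [C@H]1(O)C[C@@H](C(C)=C)CC=C1C | intermediate
3 | (1S,5S)-cis-carveol tert-butyldimethylsilyl ether | [C@H]1(O[Si](C)(C)C(C)(C)C)C[C@@H](C(C)=C)CC=C1C | intermediate
4 | (4S,6S)-4-(tert-butyldimethylsilyloxy)-3-methyl-6-(prop-1-en-2-yl)cyclohex-2-en-1-one | [C@H]1(O[Si](C)(C)C(C)(C)C)C[C@@H](C(C)=C)C(=O)C=C1C | intermediate
5 | 4-methoxybenzyl alcohol | COc1ccc(CO)cc1 | starting material
6 | 4-methoxybenzyl vinyl ether | C=COCc1ccc(OC)cc1 | intermediate
7 | 1,2-dibromoethyl 4-methoxybenzyl ether (racemic, not isolated) | BrCC(Br)OCc1ccc(OC)cc1 | intermediate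
8 | (Z)-1-bromo-2-(4-methoxybenzyloxy)ethene | Br/C=C\OCc1ccc(OC)cc1 | intermediate
9 | (Z)-2-(4-methoxybenzyloxy)ethenyllithium (not isolated) | [Li]/C=C\OCc1ccc(OC)cc1 | intermediate
10 | (1S,4S,6S)-4-(tert-butyldimethylsilyloxy)-1-[(Z)-2-(4-methoxybenzyloxy)ethenyl]-3-methyl-6-(prop-1-en-2-yl)cyclohex-2-en-1-ol (alkenyl trans to isopropenyl) | [C@H]1(O[Si](C)(C)C(C)(C)C)C[C@@H](C(C)=C)[C@](O)(/C=C\OCc2ccc(OC)cc2)C=C1C | intermediate
11 | potassium alkoxide of 10 (not isolated) | [C@H]1(O[Si](C)(C)C(C)(C)C)C[C@@H](C(C)=C)[C@]([O-])(/C=C\OCc2ccc(OC)cc2)C=C1C.[K+] | intermediate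
12 | potassium (3S,8R)-3-(tert-butyldimethylsilyloxy)-8-(4-methoxybenzyloxy)-4,10-dimethylcyclodeca-1(10)E,4Z,6-trien-6-olate, C5 and C8 trans across C6=C7 (not isolated) | [C@@H]1(O[Si](C)(C)C(C)(C)C)/C(C)=C\C([O-])=C\[C@H](OCc2ccc(OC)cc2)C/C(C)=C/C1.[K+] | intermediate
13 | (3S,8R)-3-(tert-butyldimethylsilyloxy)-8-(4-methoxybenzyloxy)-4,10-dimethylcyclodeca-1(10)E,4Z,6-trien-6-yl trifluoromethanesulfonate, C5 and C8 trans across C6=C7 | [C@@H]1(O[Si](C)(C)C(C)(C)C)/C(C)=C\C(OS(=O)(=O)C(F)(F)F)=C\[C@H](OCc2ccc(OC)cc2)C/C(C)=C/C1 | intermediate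
14 | (3S,8R)-3-(tert-butyldimethylsilyloxy)-8-(4-methoxybenzyloxy)-4,10-dimethylcyclodeca-1(10)E,4Z,6E-triene | [C@@H]1(O[Si](C)(C)C(C)(C)C)/C(C)=C\C=C\[C@H](OCc2ccc(OC)cc2)C/C(C)=C/C1 | intermediate
15 | 2-bromoacrylic acid | C=C(Br)C(=O)O | starting material
16 | (3S,6R,7R,8R)-3-(tert-butyldimethylsilyloxy)-8-(4-methoxybenzyloxy)germacra-1(10)E,4Z,11(13)-trien-12,6-olide | C=C1C(=O)O[C@@H]2/C=C(/C)[C@@H](O[Si](C)(C)C(C)(C)C)C/C=C(\C)C[C@@H](OCc3ccc(OC)cc3)[C@@H]12 | intermediate
17 | (3S,6R,7R,8R)-3-(tert-butyldimethylsilyloxy)-8-hydroxygermacra-1(10)E,4Z,11(13)-trien-12,6-olide | C=C1C(=O)O[C@@H]2/C=C(/C)[C@@H](O[Si](C)(C)C(C)(C)C)C/C=C(\C)C[C@@H](O)[C@@H]12 | intermediate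
18 | methyl angelate, methyl (Z)-2-methylbut-2-enoate | C/C=C(/C)C(=O)OC | starting material
19 | (Z)-2-methylbut-2-en-1-ol | C/C=C(/C)CO | intermediate
20 | [(2R,3S)-2,3-dimethyloxiran-2-yl]methanol | OC[C@@]1(C)O[C@H]1C | intermediate
21 | (2S,3S)-2,3-dimethyloxirane-2-carbaldehyde (not isolated) | O=C[C@@]1(C)O[C@H]1C | intermediate
22 | (2S,3S)-2,3-dimethyloxirane-2-carboxylic acid | OC(=O)[C@@]1(C)O[C@H]1C | intermediate
23 | (2S,3S)-2,3-dimethyloxirane-2-carboxylic 2,4,6-trichlorobenzoic anhydride (not isolated) | O=C(OC(=O)[C@@]1(C)O[C@H]1C)c1c(Cl)cc(Cl)cc1Cl | intermediate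
24 | (3S,6R,7R,8R)-3-(tert-butyldimethylsilyloxy)-8-[(2S,3S)-2,3-epoxy-2-methylbutanoyloxy]germacra-1(10)E,4Z,11(13)-trien-12,6-olide | C=C1C(=O)O[C@@H]2/C=C(/C)[C@@H](O[Si](C)(C)C(C)(C)C)C/C=C(\C)C[C@@H](OC(=O)[C@@]3(C)O[C@H]3C)[C@@H]12 | intermediate
25 | (3S,6R,7R,8R)-8-[(2S,3S)-2,3-epoxy-2-methylbutanoyloxy]-3-hydroxygermacra-1(10)E,4Z,11(13)-trien-12,6-olide | C=C1C(=O)O[C@@H]2/C=C(/C)[C@@H](O)C/C=C(\C)C[C@@H](OC(=O)[C@@]3(C)O[C@H]3C)[C@@H]12 | intermediate
26 | (3S,6R,7R,8R)-8-[(2S,3S)-2,3-epoxy-2-methylbutanoyloxy]-3-(3-methylbutanoyloxy)germacra-1(10)E,4Z,11(13)-trien-12,6-olide | C=C1C(=O)O[C@@H]2/C=C(/C)[C@@H](OC(=O)CC(C)C)C/C=C(\C)C[C@@H](OC(=O)[C@@]3(C)O[C@H]3C)[C@@H]12 | intermediate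
27 | (1R,3S,6R,7R,8R,10R)-1,10-epoxy-8-[(2S,3S)-2,3-epoxy-2-methylbutanoyloxy]-3-(3-methylbutanoyloxy)germacra-4Z,11(13)-dien-12,6-olide | C=C1C(=O)O[C@@H]2/C=C(/C)[C@@H](OC(=O)CC(C)C)C[C@H]3O[C@]3(C)C[C@@H](OC(=O)[C@@]3(C)O[C@H]3C)[C@@H]12 | target

**Count and risks**

Total step count: 17. Longest linear sequence: 12 steps (1, 2, 3, 6, 7, 8, 9, 10, 14, 15, 16, 17).

Most likely to fail:

Step 9 (key annulation). What may go wrong: carbopalladation on the ring‑covered face of C6=C7 or at the wrong diene terminus, β‑hydride elimination of the π‑allyl intermediate to a triene acid, or Cope ring contraction of 14 before it is consumed.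

Step 7 (oxy‑Cope/triflation). What may go wrong: β‑elimination of 4‑methoxybenzyloxide from dienolate 12 before it is sulfonylated, or erosion of the enolate geometry. The fallback sets out from 10 and comes back at 14. The elimination is accepted and driven to completion (KN(SiMe3)2, 18-crown-6, THF, 23 °C) to give the cross‑conjugated trienone F1. NaBH4/CeCl3 gives the 6S bis‑allylic alcohol F2; its 6R epimer is recycled by oxidation. A perrhenate‑catalysed suprafacial 1,3‑transposition of the hydroxyl group (Ph3SiOReO3, Et2O, −40 °C), driven by conjugation of the new 6E olefin with C4=C5, moves the oxygen to C8 and should give the 8R dienol F3. 4-Methoxybenzyl trichloroacetimidate with La(OTf)3 then gives 14.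

Step 17 (epoxidation). What may go wrong: peracid attack on the inner face of C1=C10, or acid‑induced transannular opening of the epoxide once formed. The fallback sets out from 26 and comes back at 27. Oxygen is delivered under reagent control with the D‑fructose‑derived Shi ketone and KHSO5 (pH 10.5 buffer, MeCN/dimethoxymethane, 0 °C). Its spiro transition state should give the R,R epoxide of a trans‑trisubstituted olefin under non‑acidic conditions and ignore the electron‑poor C4=C5 and C11=C13 olefins. This fallback makes no new compound, F0.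

**Further compounds**

F1 | step 7 | (3S)-3-(tert-butyldimethylsilyloxy)-4,10-dimethylcyclodeca-1(10)E,4Z,7Z-trien-6-one | [C@@H]1(O[Si](C)(C)C(C)(C)C)/C(C)=C\C(=O)/C=C\C/C(C)=C/C1
F2 | step 7 | (3S,6S)-3-(tert-butyldimethylsilyloxy)-4,10-dimethylcyclodeca-1(10)E,4Z,7Z-trien-6-ol | [C@@H]1(O[Si](C)(C)C(C)(C)C)/C(C)=C\[C@@H](O)/C=C\C/C(C)=C/C1
F3 | step 7 | (3S,8R)-3-(tert-butyldimethylsilyloxy)-4,10-dimethylcyclodeca-1(10)E,4Z,6E-trien-8-ol | [C@@H]1(O[Si](C)(C)C(C)(C)C)/C(C)=C\C=C\[C@H](O)C/C(C)=C/C1
F0 | step 17 | none | none
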